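In a closed flask the charged Q is conserved: it is solid, dissolved, or bound in adduct, with one Q in each D.

| setting | gamma | zeta | flask |
|---|---|---|---|
| L | 0.14 M | 0.22 M | 0.10 M |
| Q | 0.095 M | 0.095 M | 0.0950 M |
| remark | run made earlier | run made earlier |  |
| time |  |  | 30 min |

| run | time / min | D / % |
|---|---|---|
| gamma | 2.00 | 2.6 |
| gamma | 6.00 | 5.2 |
| gamma | 12.0 | 13.7 |
| gamma | 15.0 | 15.9 |
| gamma | 25.0 | 30.3 |
| zeta | 2.00 | 0 |
| zeta | 4.00 | 2.9 |
| zeta | 6.00 | 3.9 |
| zeta | 12.0 | 11.9 |
| zeta | 25.0 | 23.4 |

(each reading ± 1 percentage point)

- solid, in amounts per volume of the solution: Q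
- at the start none of Q is in solution

1. amount of D at 30 min, in percent of the L charged
2. the change that raises the amount of D at 30 min, in percent of the L charged most ("none" if none brings more than 2 percentage points) (Tuesday's / Saturday's / none)
3. amount of D at 30 min, in percent of the L charged, after Tuesday's

- Tuesday's: doubling the solubility of Q, all else as stated
- Saturday's: doubling the dissolution coefficient of Q, all else as stated

The two runs seem to disagree at 25.0 min: zeta, charged with more L, reads 23.4% D against 30.3% in gamma. In molar terms the order turns, with [D] at 0.0424 M in gamma and 0.0515 M in zeta. L rose by a factor of 1.57 but [D] by 1.21, so the percentage fell because its denominator grew faster.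

We therefore reckon in Q, the limiting reagent of this flask, with 0.0950 M against 0.10 M of L. Reading its last D as the Q taken up, which leaves any further adduct uncounted, gamma takes up Q at about 0.00170 M min⁻¹ on average, and the charge of Q divided by that uptake rate is the spending time 56.0 min. If this flask takes up Q as gamma did, which is our assumption, 46.4% of its Q remains at 30 min. The Q taken up equals 51.0% of the L charged, shared between D and any further adduct.

The forecast gives 40% of D, a different quantity from ours, and names Tuesday's with 67%, holding that “rate depends only weakly on L”.

The flask gives 38.8%, and Tuesday's is best at 49.4%, a gain of 11 percentage points against 8.9 points for Saturday's.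

    L + E → D (k = 0.0241 L mol⁻¹ s⁻¹)
    E + D → X (k = 0.0109 L mol⁻¹ s⁻¹)
    E + X → J (k = 0.0178 L mol⁻¹ s⁻¹)
    Q ⇌ E, rate k4*(cs4 - [E]) while solid is left; crystals form when [E] > cs4 (solubility = 45.0 mM, k = 0.00123 s⁻¹)

This flask has not come to rest at 30 min: 45% of its Q remains as solid or E, against our 46.4%. The same flask read at 50 min has solid Q at 0% and E at 0.00949 M, which is 9.99% of the charge, against 10.7% from the spending time. Left for 300 min, this flask would still raise D from 38.8% to 51.2% and lower L from 55.1% to 29.5%, while X reaches 13.9% and J 5.29%. By then [D] + 2[X] + 3[J] is 0.0950 M, with E down to 1.17 × 10⁻¹² M.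

(All runs were generated by integration with constants of no real substance; noise was put on by code.)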